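Begin from slowness: the reagent, charged in the smaller amount, loses ground at no more than 0.0340 min⁻¹ per unit of its own amount, even with the catalyst wholly bound, and that is slower than substrate opening with the catalyst wholly free and than the side reaction in this flask.

    substrate + free catalyst → free catalyst + open intermediate (k1 = 6500 L mol⁻¹ min⁻¹)
    free catalyst + open intermediate ⇌ catalyst intermediate (K2 = 200 L mol⁻¹, k2 = 6900 L mol⁻¹ min⁻¹)
    reagent + catalyst intermediate → free catalyst + target (k3 = 3700 L mol⁻¹ min⁻¹)
    open intermediate → side product (k4 = 0.15 min⁻¹)

substrate 11 mM; reagent 7.70 mM; free catalyst 9.2 µM

- the form that holds most of the catalyst when 50 % of the substrate are converted (catalyst intermediate / free catalyst)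
- its share of the catalyst then
- apparent order in reagent when 50 % of the substrate are converted (percent change of the rate of making target for one percent more reagent charged)
- apparent order in free catalyst when 50 % of the substrate are converted (percent change of the rate of making target for one percent more free catalyst charged)

Climb down the ladder from the fastest rung. Catalyst intermediate leaves its form at 63.0 min⁻¹, back to free catalyst or on to target, with reagent as charged, and this is far faster than the side reaction, so treat the two catalyst forms as balanced at each moment. Their ratio, bound over free, is then the open intermediate fraction y divided by the half-binding level, the fraction of the substrate charge at which open intermediate holds bound and free catalyst equal, 0.830.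

On the next rung, open intermediate goes to side product at 0.15 min⁻¹, faster than substrate opens, so let it follow the substrate. With half the substrate left, estimate y as 0.199 times the free share, and that share is the half-binding level over itself plus y. Solve this pair to get y = 0.166 and a free share of 83.3 %, so free catalyst is the resting state.

On the lowest rung, write the reagent balance: reagent lost equals target made, at an estimated 0.00568 min⁻¹ per unit of what remains. Over an estimated substrate half-life of 13.9 min that comes to an estimated 7.90 % of its charge, so, as an approximation, reckon with the reagent as charged. Differentiating the same lines at fixed conversion, with y held for the reagent, gives my orders: 0.623 in reagent and 1.71 in catalyst.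

The forecast says free catalyst at 83 %, with orders 0.65 and 1.55, and notes “Side-product loss dominates I.” Its share stands close to mine, but my reagent order is lower and my catalyst order higher.

The flask gives free catalyst at 83.0 %, with orders 0.65 and 1.6. At 15.0 min, open intermediate is made at 0.843 of the rate at which it is used up, each step taken net. Now put the half-binding level to work early in the run, at 1.50 min, when reagent stands at 99.8 % of its charge: open intermediate at 7.19 % of the substrate charge divided by 0.830 predicts a bound-to-free ratio of 0.0866, and the flask holds catalyst intermediate at 7.93 % of the catalyst charged against free catalyst at 92.1 %, a ratio of 0.0861.

The constants are assumed, and the outcome is calculated.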